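**Plan**

- Retrosynthesis: the hydroquinone ring is opened at C1'–C2', C2'–C3' and C5'–C6' (carbene complex + alkyne + CO), leaving a 2-ethynylfuran. The next cuts are the C5–furan C3 bond (conjugate addition), the C7=C8 and C5=C6 alkenes (two Wittig reactions) and the alkyne carbon (aldehyde homologation).
- Enabling feature: the benzene ring has oxygens at C2' and C5' (para) and one carbon substituent, furan C5 on C1', ortho to the C2' oxygen. An alkenyl(alkoxy)carbene, a terminal alkyne and CO assemble exactly this pattern.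
- Forward: the furan is bought. A 3-furyl boronate carrying a silyl-capped 5-ethynyl group is joined at C5 to the C1–C7 enal, the chain is finished by isopropylidenation, the alkyne is freed, and the benzene ring is built last on it. Saponification and an oxidation/reduction pair then release the hydroquinone acid.
- Stereochemistry: C3 (R) is bought in methyl hydrogen (R)-3-methylglutarate. C5 (S) is set by a rhodium–chiral diene 1,4-addition under catalyst control.

Key step: step 11

Assumption: hemiester 6 is bought as the single (R)-enantiomer; the facial sense of step 7 is assigned from the usual model for rhodium–diene additions to linear (E)-acceptors and is to be confirmed on the first batch (the ligand antipode is equally available).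

**Step 1**
Reactants: 1 4-bromofuran-2-carbaldehyde
Product: 2 4-bromo-2-ethynylfuran
Conditions: dimethyl (1-diazo-2-oxopropyl)phosphonate, K2CO3, MeOH, 0 °C to rt
Reagents that add atoms: dimethyl (1-diazo-2-oxopropyl)phosphonate, CC(=O)C(=[N+]=[N-])P(=O)(OC)OC
Why: Ohira–Bestmann (Seyferth–Gilbert) homologation should convert the non-enolisable heteroaryl aldehyde into the terminal alkyne under conditions that leave the bromofuran untouched.

**Step 2**
Reactants: 2 4-bromo-2-ethynylfuran
Product: 4 [(4-bromofuran-2-yl)ethynyl]tri(propan-2-yl)silane, via lithium acetylide 3 (not isolated)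
Conditions: LiN(SiMe3)2, THF, −78 °C; iPr3SiOTf, −78 °C to 0 °C
Reagents that add atoms: triisopropylsilyl trifluoromethanesulfonate, CC(C)[Si](OS(=O)(=O)C(F)(F)F)(C(C)C)C(C)C
Why: Deprotonation and C-silylation of a terminal alkyne, in which the amide base removes only the acetylenic proton (no bromine–lithium exchange, no furan metalation) and the bulky silyl cap is chosen to survive the later palladium, rhodium, hydroxide and ylide steps.

**Step 3**
Reactants: 4 [(4-bromofuran-2-yl)ethynyl]tri(propan-2-yl)silane
Product: 5 4,4,5,5-tetramethyl-2-(5-{[tri(propan-2-yl)silyl]ethynyl}furan-3-yl)-1,3,2-dioxaborolane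
Conditions: B2pin2, Pd(dppf)Cl2 (3 mol%), KOAc, 1,4-dioxane, 85 °C
Reagents that add atoms: bis(pinacolato)diboron, CC1(C)OB(OC1(C)C)B1OC(C)(C)C(C)(C)O1
Why: Miyaura borylation of a heteroaryl bromide through zerovalent palladium should give a 3-furyl boronate, a class far less prone to protodeboronation than 2-furyl boronates.

**Step 4**
Reactants: 6 (3R)-5-methoxy-3-methyl-5-oxopentanoic acid (methyl hydrogen (R)-3-methylglutarate)
Product: 7 methyl (3R)-5-hydroxy-3-methylpentanoate
Conditions: BH3·SMe2, THF, 0 °C to rt; then H2O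
Reagents that add atoms: none
Why: Chemoselective borane reduction of a carboxylic acid in the presence of a methyl ester should give the hydroxy ester without touching the C3 stereocentre.

**Step 5**
Reactants: 7 methyl (3R)-5-hydroxy-3-methylpentanoate
Product: 8 methyl (3R)-3-methyl-5-oxopentanoate
Conditions: TEMPO (10 mol%), PhI(OAc)2, CH2Cl2, rt
Reagents that add atoms: none
Why: The nitroxyl-catalysed oxidation with PhI(OAc)2 stops at the aldehyde and is neither basic nor strongly acidic, so lactonisation is avoided and the β-stereocentre cannot epimerise.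

**Step 6**
Reactants: 8 methyl (3R)-3-methyl-5-oxopentanoate
Product: 9 methyl (3R,5E)-3-methyl-7-oxohept-5-enoate
Conditions: Ph3P=CHCHO, toluene, 80 °C
Reagents that add atoms: (triphenylphosphoranylidene)acetaldehyde, O=CC=P(c1ccccc1)(c1ccccc1)c1ccccc1
Why: Wittig olefination with the stabilised formylmethylene ylide should give the (E)-enal, with a near-stoichiometric charge of ylide limiting a second homologation.

**Step 7**
Reactants: 9 methyl (3R,5E)-3-methyl-7-oxohept-5-enoate; 5 4,4,5,5-tetramethyl-2-(5-{[tri(propan-2-yl)silyl]ethynyl}furan-3-yl)-1,3,2-dioxaborolane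
Product: 10 methyl (3R,5S)-3-methyl-7-oxo-5-(5-{[tri(propan-2-yl)silyl]ethynyl}furan-3-yl)heptanoate
Conditions: [RhCl(C2H4)2]2 (2.5 mol%), (1R,4R)-2,5-diphenylbicyclo[2.2.2]octa-2,5-diene (5.5 mol%), KOH (0.2 equiv), 1,4-dioxane/H2O 10:1, 40 °C
Reagents that add atoms: none
Why: Hayashi–Miyaura 1,4-addition, in which the furyl group passes from boron to monovalent rhodium and inserts the enal; chiral diene ligands favour 1,4- over 1,2-addition to enals, and the (R,R)-diene is expected to deliver the furyl group to the Si face of C5, setting 5S under catalyst control while the remote C3 centre and the bulky silylalkyne stay out of play.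

**Step 8**
Reactants: 10 methyl (3R,5S)-3-methyl-7-oxo-5-(5-{[tri(propan-2-yl)silyl]ethynyl}furan-3-yl)heptanoate
Product: 11 methyl (3R,5S)-3,8-dimethyl-5-(5-{[tri(propan-2-yl)silyl]ethynyl}furan-3-yl)non-7-enoate
Conditions: iPrPPh3I, n-BuLi, THF, 0 °C; then 10, −78 °C to 0 °C
Reagents that add atoms: isopropyltriphenylphosphonium iodide, CC(C)[P+](c1ccccc1)(c1ccccc1)c1ccccc1.[I-]
Why: Wittig olefination with the non-stabilised isopropylidene ylide, which should take the aldehyde much faster than the methyl ester at low temperature; C5 is β to the aldehyde and is not at risk.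

**Step 9**
Reactants: 11 methyl (3R,5S)-3,8-dimethyl-5-(5-{[tri(propan-2-yl)silyl]ethynyl}furan-3-yl)non-7-enoate
Product: 12 methyl (3R,5S)-5-(5-ethynylfuran-3-yl)-3,8-dimethylnon-7-enoate
Conditions: Bu4NF, THF, 0 °C
Reagents that add atoms: none
Why: Fluoride-induced protodesilylation of an alkynylsilane should free the terminal alkyne while ester, furan and alkene remain inert; the ethynylfuran is used at once.

**Step 10**
Reactants: 13 (E)-(2-bromovinyl)trimethylsilane; 14 chromium hexacarbonyl
Product: 17 pentacarbonyl[(E)-1-methoxy-3-(trimethylsilyl)prop-2-en-1-ylidene]chromium, via vinyllithium 15 (not isolated), via lithium acylchromate 16 (not isolated)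
Conditions: t-BuLi (2 equiv), Et2O, −78 °C; Cr(CO)6, Et2O/THF, −78 °C to rt; Me3OBF4, CH2Cl2/H2O, 0 °C
Reagents that add atoms: trimethyloxonium tetrafluoroborate, C[O+](C)C.F[B-](F)(F)F
Why: Fischer carbene synthesis, in which bromine–lithium exchange with retention of the (E)-geometry, addition of the vinyllithium to a CO ligand of zerovalent chromium and O-methylation of the acylmetalate should give the known silylvinyl methoxycarbene complex.

**Step 11**
Reactants: 12 methyl (3R,5S)-5-(5-ethynylfuran-3-yl)-3,8-dimethylnon-7-enoate; 17 pentacarbonyl[(E)-1-methoxy-3-(trimethylsilyl)prop-2-en-1-ylidene]chromium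
Product: 19 methyl (3R,5S)-5-{5-[5-methoxy-2-(trimethylsilyloxy)phenyl]furan-3-yl}-3,8-dimethylnon-7-enoate, via arene tricarbonylchromium complex 18 (not isolated)
Conditions: 17 (1.5 equiv), THF (0.05 M), argon, 50 °C; then air, Et2O, filtration through Celite
Reagents that add atoms: none
Why: Thermal loss of a cis CO ligand from 17 lets the alkyne of 12 coordinate and insert into the chromium–carbene bond to give an η3-vinylcarbene, CO insertion gives an η4-dienylketene, and six-electron electrocyclisation closes a chromium-bound cyclohexa-2,4-dienone whose former vinyl terminus carries H and SiMe3. A 1,3-shift of silicon from that carbon to the carbonyl oxygen aromatises the ring to the aryl silyl ether complex 18, and air strips the Cr(CO)3 unit to leave 19, which is carried forward crude because the aryl trimethylsilyl ether is labile. The closest known reaction is the Dötz benzannulation of alkenyl(alkoxy)carbene chromium complexes with terminal alkynes, with trans-β-silylvinyl complexes serving as stable stand-ins for the polymerisation-prone parent vinylcarbene. The one ring formed, the benzene ring, is closed by disrotatory 6π-electrocyclisation of the dienylketene, a formal [3+2+1] union of three carbene-ligand carbons, two alkyne carbons and one CO; no stereocentre is created and C3 and C5 are remote from the reacting atoms. The step needs regioselective insertion, which the terminal alkyne secures on steric grounds: its CH carbon bonds to the carbene carbon (C5'–C6') and the furyl-bearing carbon to the CO carbon (C1'–C2'), so the furan sits ortho to the silyloxy group and the two oxygens are para. It also needs the carbene to choose the alkyne over the trisubstituted alkene and the furan, which is the normal order of reactivity at 50 °C, while the ester is a spectator.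

**Step 12**
Reactants: 19 methyl (3R,5S)-5-{5-[5-methoxy-2-(trimethylsilyloxy)phenyl]furan-3-yl}-3,8-dimethylnon-7-enoate
Product: 20 (3R,5S)-5-[5-(2-hydroxy-5-methoxyphenyl)furan-3-yl]-3,8-dimethylnon-7-enoic acid
Conditions: LiOH, THF/MeOH/H2O (degassed), rt; then 1 M HCl to pH 4, 0 °C
Reagents that add atoms: lithium hydroxide, [Li+].[OH-]
Why: Saponification of the methyl ester, which at the same time cleaves the labile aryl trimethylsilyl ether so that silylated and free phenol converge on one product; no stereocentre is α to the carboxyl group.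

**Step 13**
Reactants: 20 (3R,5S)-5-[5-(2-hydroxy-5-methoxyphenyl)furan-3-yl]-3,8-dimethylnon-7-enoic acid
Product: 22 (3R,5S)-5-[5-(2,5-dihydroxyphenyl)furan-3-yl]-3,8-dimethylnon-7-enoic acid, via quinone acid 21 (not isolated)
Conditions: PhI(OAc)2, MeCN/H2O 4:1, 0 °C; then Na2S2O4, H2O/EtOAc, rt, argon
Reagents that add atoms: water, O
Why: Oxidative demethylation of a para-methoxyphenol by hypervalent iodine (water adds at the methoxy-bearing carbon and methanol is lost) should give the quinone without touching the alkene or the furan, and dithionite reduction in the same flask gives the hydroquinone so that the sensitive furyl quinone is never stored.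

**Compound list**

1 | 4-bromofuran-2-carbaldehyde | O=Cc1cc(Br)co1 | starting material
2 | 4-bromo-2-ethynylfuran | C#Cc1cc(Br)co1 | intermediate
3 | lithium (4-bromofuran-2-yl)ethynide | [Li]C#Cc1cc(Br)co1 | intermediate
4 | [(4-bromofuran-2-yl)ethynyl]tri(propan-2-yl)silane | CC(C)[Si](C#Cc1cc(Br)co1)(C(C)C)C(C)C | intermediate
5 | 4,4,5,5-tetramethyl-2-(5-{[tri(propan-2-yl)silyl]ethynyl}furan-3-yl)-1,3,2-dioxaborolane | CC(C)[Si](C#Cc1cc(B2OC(C)(C)C(C)(C)O2)co1)(C(C)C)C(C)C | intermediate
6 | (3R)-5-methoxy-3-methyl-5-oxopentanoic acid | OC(=O)C[C@@H](C)CC(=O)OC | starting material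
7 | methyl (3R)-5-hydroxy-3-methylpentanoate | OCC[C@@H](C)CC(=O)OC | intermediate
8 | methyl (3R)-3-methyl-5-oxopentanoate | O=CC[C@@H](C)CC(=O)OC | intermediate
9 | methyl (3R,5E)-3-methyl-7-oxohept-5-enoate | O=C/C=C/C[C@@H](C)CC(=O)OC | intermediate
10 | methyl (3R,5S)-3-methyl-7-oxo-5-(5-{[tri(propan-2-yl)silyl]ethynyl}furan-3-yl)heptanoate | O=CC[C@H](C[C@@H](C)CC(=O)OC)c1coc(C#C[Si](C(C)C)(C(C)C)C(C)C)c1 | intermediate
11 | methyl (3R,5S)-3,8-dimethyl-5-(5-{[tri(propan-2-yl)silyl]ethynyl}furan-3-yl)non-7-enoate | CC(C)=CC[C@H](C[C@@H](C)CC(=O)OC)c1coc(C#C[Si](C(C)C)(C(C)C)C(C)C)c1 | intermediate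
12 | methyl (3R,5S)-5-(5-ethynylfuran-3-yl)-3,8-dimethylnon-7-enoate | CC(C)=CC[C@H](C[C@@H](C)CC(=O)OC)c1coc(C#C)c1 | intermediate
13 | (E)-(2-bromovinyl)trimethylsilane | C[Si](C)(C)/C=C/Br | starting material
14 | chromium hexacarbonyl, Cr(CO)6 | O=C=[Cr](=C=O)(=C=O)(=C=O)(=C=O)=C=O | starting material
15 | (E)-[2-(trimethylsilyl)ethenyl]lithium | [Li]/C=C/[Si](C)(C)C | intermediate
16 | lithium pentacarbonyl[(E)-1-oxido-3-(trimethylsilyl)prop-2-en-1-ylidene]chromate | [Li+].[O-]C(/C=C/[Si](C)(C)C)=[Cr](=C=O)(=C=O)(=C=O)(=C=O)=C=O | intermediate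
17 | pentacarbonyl[(E)-1-methoxy-3-(trimethylsilyl)prop-2-en-1-ylidene]chromium | O=C=[Cr](=C=O)(=C=O)(=C=O)(=C=O)=C(OC)/C=C/[Si](C)(C)C | intermediate
18 | tricarbonyl(η6-arene)chromium complex of 19, Cr(CO)3 on the benzene ring (arene and metal fragment written as two parts) | CC(C)=CC[C@H](C[C@@H](C)CC(=O)OC)c1coc(-c2cc(OC)ccc2O[Si](C)(C)C)c1.O=C=[Cr](=C=O)=C=O | intermediate
19 | methyl (3R,5S)-5-{5-[5-methoxy-2-(trimethylsilyloxy)phenyl]furan-3-yl}-3,8-dimethylnon-7-enoate | CC(C)=CC[C@H](C[C@@H](C)CC(=O)OC)c1coc(-c2cc(OC)ccc2O[Si](C)(C)C)c1 | intermediate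
20 | (3R,5S)-5-[5-(2-hydroxy-5-methoxyphenyl)furan-3-yl]-3,8-dimethylnon-7-enoic acid | CC(C)=CC[C@H](C[C@@H](C)CC(=O)O)c1coc(-c2cc(OC)ccc2O)c1 | intermediate
21 | (3R,5S)-5-[5-(3,6-dioxocyclohexa-1,4-dien-1-yl)furan-3-yl]-3,8-dimethylnon-7-enoic acid | CC(C)=CC[C@H](C[C@@H](C)CC(=O)O)c1coc(C2=CC(=O)C=CC2=O)c1 | intermediate
22 | (3R,5S)-5-[5-(2,5-dihydroxyphenyl)furan-3-yl]-3,8-dimethylnon-7-enoic acid | CC(C)=CC[C@H](C[C@@H](C)CC(=O)O)c1coc(-c2cc(O)ccc2O)c1 | target

**Totals**

Total step count: 13. Longest linear sequence: 9 steps (1 to 22 through steps 1, 2, 3, 7, 8, 9, 11, 12, 13; the branch from 6 is equally long).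

**Steps most likely to fail**

Step 11. The ethynylfuran may polymerise before it inserts, the vinylketene may be diverted to five-membered-ring products, and the carbon-to-oxygen silyl shift may be incomplete, all on a late and precious alkyne. The fallback keeps the benzannulation but moves it to the start of the furan branch; it sets out from 2 and 17 and comes back at 20. Alkyne 2, available in quantity, is heated with 17 in THF to give [2-(4-bromofuran-2-yl)-4-methoxyphenoxy]trimethylsilane F4, and K2CO3 in MeOH on work-up gives 2-(4-bromofuran-2-yl)-4-methoxyphenol F5. Miyaura borylation as in step 3 should give 4-methoxy-2-[4-(4,4,5,5-tetramethyl-1,3,2-dioxaborolan-2-yl)furan-2-yl]phenol F6. Rhodium–diene addition of F6 to enal 9 as in step 7 should give methyl (3R,5S)-5-[5-(2-hydroxy-5-methoxyphenyl)furan-3-yl]-3-methyl-7-oxoheptanoate F7. Isopropylidenation with excess ylide (the phenol consumes one equivalent) should give methyl (3R,5S)-5-[5-(2-hydroxy-5-methoxyphenyl)furan-3-yl]-3,8-dimethylnon-7-enoate F8, which LiOH converts into 20.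

Step 7. Competing 1,2-addition to the aldehyde, protodeboronation of the furyl boronate before transmetalation, or poor facial discrimination at C5 may erode the outcome. The fallback replaces catalyst control by an auxiliary; it sets out from 8 and 4 and comes back at 10. Aldehyde 8 is condensed (LiCl, iPr2NEt, MeCN) with diethyl {2-oxo-2-[(4R)-2-oxo-4-phenyl-1,3-oxazolidin-3-yl]ethyl}phosphonate to give methyl (3R,5E)-3-methyl-7-oxo-7-[(4R)-2-oxo-4-phenyl-1,3-oxazolidin-3-yl]hept-5-enoate F1. Bromide 4 is converted with n-BuLi at −78 °C, MgBr2·OEt2 and CuBr·SMe2 into the furylcopper reagent, which should add to the chelated syn-s-cis imide on the face opposite the phenyl group to give methyl (3R,5S)-3-methyl-7-oxo-7-[(4R)-2-oxo-4-phenyl-1,3-oxazolidin-3-yl]-5-(5-{[tri(propan-2-yl)silyl]ethynyl}furan-3-yl)heptanoate F2. NaBH4 in THF/H2O should cleave the imide reductively in the presence of the methyl ester to methyl (3R,5S)-7-hydroxy-3-methyl-5-(5-{[tri(propan-2-yl)silyl]ethynyl}furan-3-yl)heptanoate F3, and oxidation as in step 5 returns 10.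

Step 13. Over-oxidation of the electron-rich arylfuran, or addition of water or acetate to the furyl quinone before it is reduced, may consume material. The fallback avoids any change of oxidation level; it sets out from 20 and comes back at 22. Acid 20 is heated with excess NaSEt in DMF at 120 °C under argon, so that the aryl methyl ether is cleaved by nucleophilic attack of thiolate on the methyl group, and careful acidification gives 22 directly.

**Further compounds**

F1 | step 7 | methyl (3R,5E)-3-methyl-7-oxo-7-[(4R)-2-oxo-4-phenyl-1,3-oxazolidin-3-yl]hept-5-enoate | O=C(/C=C/C[C@@H](C)CC(=O)OC)N1C(=O)OC[C@H]1c1ccccc1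
F2 | step 7 | methyl (3R,5S)-3-methyl-7-oxo-7-[(4R)-2-oxo-4-phenyl-1,3-oxazolidin-3-yl]-5-(5-{[tri(propan-2-yl)silyl]ethynyl}furan-3-yl)heptanoate | O=C(C[C@H](C[C@@H](C)CC(=O)OC)c1coc(C#C[Si](C(C)C)(C(C)C)C(C)C)c1)N1C(=O)OC[C@H]1c1ccccc1
F3 | step 7 | methyl (3R,5S)-7-hydroxy-3-methyl-5-(5-{[tri(propan-2-yl)silyl]ethynyl}furan-3-yl)heptanoate | OCC[C@H](C[C@@H](C)CC(=O)OC)c1coc(C#C[Si](C(C)C)(C(C)C)C(C)C)c1
F4 | step 11 | [2-(4-bromofuran-2-yl)-4-methoxyphenoxy]trimethylsilane | COc1ccc(O[Si](C)(C)C)c(-c2cc(Br)co2)c1
F5 | step 11 | 2-(4-bromofuran-2-yl)-4-methoxyphenol | COc1ccc(O)c(-c2cc(Br)co2)c1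
F6 | step 11 | 4-methoxy-2-[4-(4,4,5,5-tetramethyl-1,3,2-dioxaborolan-2-yl)furan-2-yl]phenol | COc1ccc(O)c(-c2cc(B3OC(C)(C)C(C)(C)O3)co2)c1
F7 | step 11 | methyl (3R,5S)-5-[5-(2-hydroxy-5-methoxyphenyl)furan-3-yl]-3-methyl-7-oxoheptanoate | O=CC[C@H](C[C@@H](C)CC(=O)OC)c1coc(-c2cc(OC)ccc2O)c1
F8 | step 11 | methyl (3R,5S)-5-[5-(2-hydroxy-5-methoxyphenyl)furan-3-yl]-3,8-dimethylnon-7-enoate | CC(C)=CC[C@H](C[C@@H](C)CC(=O)OC)c1coc(-c2cc(OC)ccc2O)c1
F0 | step 13 | none | none
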